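The data were computed for an exercise; scatter was added.

3 questions stood before me about the amount of X after 5.0 d in 5 new flasks: their order, the top value and the bottom value.

| flask | J | E | G | remark | time |
|---|---|---|---|---|---|
| spring | 0.17 M | 0.80 equiv | 1 mol% | run made earlier |  |
| autumn | 0.29 M | 0.80 equiv | 1 mol% | run made earlier |  |
| winter | 0.52 M | 0.80 equiv | 1 mol% | run made earlier |  |
| midnight | 0.30 M | 0.64 equiv | 1 mol% | run made earlier |  |
| teal | 0.30 M | 2.40 equiv | 0.3 mol% |  | 5.0 d |
| violet | 0.30 M | 0.400 equiv | 1 mol% |  | 5.0 d |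
| blue | 0.50 M | 0.800 equiv | 3 mol% |  | 5.0 d |
| red | 0.30 M | 0.800 equiv | 1 mol% |  | 5.0 d |
| grey | 0.20 M | 0.200 equiv | 4 mol% |  | 5.0 d |

| run | time / d | X / % | J / % |
|---|---|---|---|
| spring | 0.208 | 8.3 | 62.8 |
| spring | 0.417 | 19.4 | 44.8 |
| spring | 0.625 | 27.2 | 34.9 |
| spring | 1.25 | 40.9 | 20.2 |
| spring | 2.50 | 43.7 | 11.1 |
| autumn | 0.208 | 17.9 | 50.3 |
| autumn | 0.625 | 40.4 | 24.9 |
| autumn | 1.25 | 48.4 | 13.3 |
| autumn | 1.67 | 49.3 | 11.7 |
| autumn | 2.50 | 50.2 | 8.5 |
| winter | 0.500 | 49.6 | 18.0 |
| winter | 1.04 | 53.1 | 12.4 |
| winter | 1.67 | 52.6 | 8.5 |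
| winter | 2.08 | 53.0 | 7.6 |
| winter | 2.50 | 52.6 | 8.0 |
| midnight | 0.208 | 16.0 | 50.8 |
| midnight | 0.625 | 37.4 | 25.6 |
| midnight | 1.25 | 43.0 | 15.7 |
| midnight | 1.67 | 43.2 | 12.9 |
| midnight | 2.50 | 43.2 | 8.6 |

(standard deviation of a reading: 0.5 percentage points)

* the flasks by amount of X, in percent of the J charged, highest first, at 5.0 d (teal / violet / blue / red / grey)
* the amount of X, in percent of the J charged of the flask you put first, at 5.0 d
* the amount of X, in percent of the J charged of the flask you put last, at 5.0 d

- amounts and yields of X count L too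
- given per volume of solution although it is solid: L
- what may be going on: J + G <-> G + Q; G + Q <-> Z; E + Z <-> G + X; L <-> X; 2 E -> D

I read the steps thus: on G, J turns into Q; G takes up Q as Z; E meets Z and gives X and G back; X can come out as L; pairs of E burn to D. I watched the autumn run in slow motion. At 0.208 d, J stood at 50.3% and X at 17.9%, so 31.8% of the J charged was already in neither. In the middle, at 0.625 d, X had reached 40.4%. At the end X stalled near 50.2% while J still fell to 8.5%, although 0.80 equiv of E had gone in, so I took E for the limiting reagent and supposed that burning had taken the difference.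

Burning goes with [E]² and capture with [E][Z], so, with [Z] taken as steady, each E spent gives less X the more E is still there: a gain of 1/(1+be), with e the equivalents of E remaining. Summed over the run, this gives a plateau of ln(1+be)/b for a charge e. The last readings of autumn and midnight, two runs nearly alike in [J], gave a last-stretch gain of 0.437, hence a first b of 1.79. Put back into the autumn plateau, this returned 1.77, my burn number b at 1 mol%: E lost to burning per E captured, per equivalent of E present.

I let b fall inversely with the loading of G and ignored the drift with [J] between spring and winter. That gave blue 65.5%, red 49.9%, teal 46.1%, violet 30.3% and grey 19.2%.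

The forecast, holding that “E is split between productive capture and second-order self-destruction”, gave blue > red > teal > violet > grey, with 62% for the first flask and 19% for the last. Its order was mine, but its top was lower than my 65.5%, and it put teal at about 33 percent against my 46.1%.

The flasks gave blue > red > teal > violet > grey: blue 65.6%, red 49.5%, teal 40.3%, violet 30.6%, grey 17.8%.

    J + G ⇌ G + Q (K = 5.70, k = 0.0190 M⁻¹ s⁻¹)
    G + Q ⇌ Z (K = 30.0 M⁻¹, k = 0.0260 M⁻¹ s⁻¹)
    E + Z ⇌ G + X (K = 2.90, k = 0.0260 M⁻¹ s⁻¹)
    L ⇌ X, rate k4*(cs4 - [X]) while solid is left; crystals form when [X] > cs4 (solubility = 0.0870 M, k = 6.40 × 10⁻⁴ s⁻¹)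
    2 E → D (k = 4.90 × 10⁻⁵ M⁻¹ s⁻¹)

In grey at 5.00 d the step between E + Z and G + X relaxed, by that step alone, with a half-life of 0.333 h, shorter than the 0.226 d of the step between J and Q and short against the 5.0 d of the run, and beside 17.8% of X grey still held 7.58% of its E unbound. Scaled to grey's loading my burn number was 0.442, which had sent 4.17% of grey's E to burning where the D formed accounts for 3.57%, and for the neighbour of grey charged with 0.800 equiv of E the same number reckoned 68.5% of X where that flask gave 57.1%.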